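How far E outruns L in the flask at the latest time asked depends on what fraction of L is left then, so the reckoning follows fractions left.

| setting | west | south-east | north | flask |
|---|---|---|---|---|
| J | 10 mM | 10 mM | 10 mM | 10 mM |
| G | 20 mM | 20 mM | 10 mM | 20.0 mM |
| Q | 35 mM | 55 mM | 25 mM | 25.0 mM |
| remark | run made earlier | run made earlier | run made earlier |  |
| time |  |  |  | 3.0 d |

- west (time / d: E / %, L / %, J / %): 0.250: 6.6, 8.7, 46.0; 0.625: 9.4, 7.1, 14.3; 1.25: 11.1, 3.2, 2.5; 2.08: 11.5, 1.6, 0.6; 3.00: 12.1, 0.9, 0; 4.00: 11.0, 0.1, 0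
- south-east (time / d: E / %, L / %, J / %): 0.625: 13.7, 6.9, 14.8; 1.25: 17.3, 4.0, 2.6; 1.67: 17.7, 1.4, 0.8; 2.50: 16.4, 0.7, 0.8; 3.00: 16.7, 0, 0.3; 4.00: 18.6, 0.5, 0.8
- north (time / d: E / %, L / %, J / %): 0.625: 7.7, 6.0, 15.1; 1.25: 8.2, 4.2, 2.6; 2.00: 10.2, 1.8, 0.7; 3.00: 10.1, 0.4, 0; 4.00: 10.0, 0.4, 0

(scatter of a reading: 0.5 percentage points)



* ratio of E to L at 40 min
* ratio of E to L at 6.0 h
* ratio of E to L at 3.0 d

Two rates matter. J falls at 3.11 d⁻¹, since the west run keeps 14.3 % of it at 0.625 d. The other rate belongs to L, which J feeds while L is being lost. At the first west reading, L stands at 16.1 % of the J lost, and this reckoning takes that as the share fed to L. From 0.625 d to 1.25 d, west L falls from 7.1 % to 3.2 % despite that feed. The L lost, divided by the mean L and the interval, gives 1.80 d⁻¹. This is the clearance rate, the pseudo-first-order fraction of L lost per day. The north run, at half the cG, gives 1.20 d⁻¹, so the flask, at west's cG, takes west's rate.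

Clearance is slower than the loss of J, so late L follows clearance. The fraction left is 0.449 %, and the feed raises it by a factor of 2.37. That puts flask L near 0.172 %. For E, this reckoning starts from the west run, which has the flask's cG, and assumes that E scales in proportion to cQ. West's 12.1 % at 3.00 d then becomes 8.64 % for the flask, so my ratio is near 50.2.

The forecast gives 0.47, 0.54 and 20, with L decaying “with a slow tail”.

The flask gives 0.358, 0.505 and 88.6.

    J → X (k = 3.54 × 10⁻⁵ s⁻¹)
    G + X → L (k = 2.86 M⁻¹ s⁻¹)
    Q + X → E (k = 0.784 M⁻¹ s⁻¹)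
    X → D (k = 0.155 s⁻¹)
    G + L → Z (k = 0.00162 M⁻¹ s⁻¹)

Flask L falls from 1.94 % at 1.50 d to 0.0960 % at 3.00 d, a clearance of 2.00 d⁻¹ beside the carried 1.80 d⁻¹. For the neighbouring flask with 12 mM of G, a straight line between the north and west rates gives 1.32 d⁻¹. The fraction left is then 1.92 %, and L comes to about 0.536 %. That neighbouring flask holds 0.497 % of L and 9.36 % of E, a ratio of 18.8.

Readings and results were generated by integration on assumed constants, and the scatter is random.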